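**Structural features**

The target 18 is a C–C-linked biflavone. An acacetin unit (unit 1: rings A and C plus a 4-methoxyphenyl ring B) is bonded through C6 of its ring A to C8'' of a genkwanin-type unit (unit 2: 5''-OH, 7''-OMe, 4-hydroxyphenyl ring B). The single C6–C8'' biaryl bond is the only link between the two 2-aryl-4H-chromen-4-ones, and it carries four ortho oxygen substituents (O5, O7, the 7''-methoxyl and O1''). There is no stereogenic centre; the hindered C6–C8'' axis is the only possible stereogenic element, and the structure carries no descriptor for it. Six phenolic oxygens must end differentiated: methyl on O4' and O7'', hydrogen on O5, O7, O5'' and O4'''. The fragile parts are the two pyranone rings, which open at O1–C2 in hot acid or strong aqueous base and can reclose through the other ortho oxygen (6/8 isomerization), and the chelated 5-hydroxyls. The real difficulty is to make a tetra-ortho-substituted biaryl bond at the less accessible C6 of unit 1 and to place it at C8'' (not C6'') of unit 2, beside the only methoxyl of that ring. Ring A of unit 2 is an acylphloroglucinol whose atoms C8a'', C8'', C7'', C6'', C5'' and C4a'' carry O, aryl, OMe, H, OH and acyl. That pattern is a 3-aryl-4-methoxy-2-pyrone (lactone carbon, C3, C4, C5, C6) plus the first carbon of a 6-(2-oxoalkyl) chain, and the key step uses it by closing the C4a''–C8a'' bond.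

**Logic of the disconnections**

18 to 17. The four O–CH2Ph bonds on O5, O7, O5'' and O4''' are cut. Carrying every free hydroxyl as a benzyl ether next to the two permanent methyl ethers removes any end-game selectivity problem among six oxygens. The forward step must cleave four benzyl ethers without reducing either C2=C3 bond.

17 to 15 (through 16). The O1''–C2'' bond is cut and the C2''=C3'' unsaturation is shifted back to an enone, so ring C of unit 2 becomes a 2'-hydroxychalcone. This reduces unit 2 to a substituted ring A plus a cinnamoyl chain. The closure must go through the oxygen next to the biaryl bond, so the other ortho oxygen has to be blocked; in 15 it is a benzyl ether.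

15 to 14. The O–benzyl bond on the exposed hydroxyl is cut. This leaves a chalcone with two free ortho hydroxyls, which is what the ring synthesis delivers. The forward step must benzylate only the hydroxyl next to C–H and leave the one wedged between the ketone and the biaryl bond.

14 to 12 (through 13). The C4a''–C8a'' bond is cut (retro-Claisen), and the resulting ester 13 is closed back to the lactone 12. A hexasubstituted benzene ring is exchanged for a pyrone with only two substituents to install, and the 7''-methoxyl arrives in place from a commercial compound. The forward step needs Claisen closure rather than aldol closure, and opening of a lactone that is flanked by a bulky aryl group.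

12 to 8 and 11. The C4a''–C4'' bond (pyrone CH2 to ketone carbon) is cut. The 6-methyl group of 8 is the only readily deprotonated position, and 11 supplies C4'', C3'', C2'' and ring B of unit 2 in one piece. The base must leave the flavone of unit 1 alone, and two equivalents are needed because the product is more acidic than 8. The acylation is placed after the halogenation and the cross-coupling so that neither sees the active methylene or the enone.

11 to 9 and 10. The C=C bond that becomes C2''–C3'' is cut. Both partners are commercial, and the forward olefination must give the E alkene.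

8 to 5 and 7. The C6–C8'' biaryl bond is cut. It is the only bond between the units, and at this stage unit 2 is still a small, flat pyrone and not a complete flavone, which eases the hindered coupling. The forward step must form a tetra-ortho-substituted bond from a di-ortho-alkoxy boron partner that is prone to protodeboronation.

7 to 6. The C3–I bond is cut. C3 is the innately nucleophilic position of 6, so one step on the commercial pyrone suffices.

5 to 4 to 3 to 2 to 1. The C6–B bond, the O5–benzyl bond, the C6–I bond and the O7–benzyl bond are cut in turn. Iodination goes to C6 only while the 5-hydroxyl is free and hydrogen-bonded, so O7 is benzylated first, C6 is iodinated next, and O5 is benzylated last. The demand is C6 over C8 selectivity in the iodination and a borylation that tolerates two ortho benzyloxy groups.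

**Other disconnections considered**

Alternative 1: Ring A of unit 1 is cut at C7–C8 and C4a–C8a, with C6–C7 re-formed in the last pericyclic event. A 4-(flavon-8-yl)-3-ethoxy-2-(silyloxymethyl)cyclobutenone A1 is heated (80 to 110 °C) with (triisopropylsilyloxy)acetylene A2. Four-electron opening to a vinylketene, (2+2) addition of A2, a second four-electron opening and six-electron closure give the pentasubstituted phenol A3.
- In favour: the biaryl bond is never made by cross-coupling. It starts as an sp3 carbon–aryl bond in A1, and the pericyclic cascade fixes the substitution pattern. O5 (ethyl ether), O7 (free) and O8a (silyl ether) emerge differentiated, so ring C of unit 1 can only close the intended way.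
- Where it is equal or better: regiocontrol of the later ring closure is at least equal to the chosen plan, and the neutral thermal conditions are better than methoxide for base-sensitive groups.
- Against: A3 holds only a silyloxymethyl group where C4, C3, C2 and ring B of unit 1 must still be built (oxidation, chain extension, cyclodehydration). The ethyl ether on O5 and the methyl ether on O5'' must both be cleaved selectively at the end. A1 itself needs a flavon-8-ylacetic acid and a ketene–alkoxyalkyne cycloaddition. The acacetin unit, available intact, would be built atom by atom.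
- Comparison: the mechanism is sound, but the route would be markedly longer than the twelve steps of the chosen plan.

Alternative 2: The C6–C8'' bond is cut directly, with O5 and O7'' tied by a methylene acetal. The 8''-iodide A4 would add oxidatively to zerovalent palladium (Pd(OAc)2, PCy3·HBF4, K2CO3, pivalic acid) and arylate C6–H by concerted metalation–deprotonation, closing a dibenzo-1,3-dioxepine and giving A5.
- In favour: both flavones enter intact and no boron reagent is needed. The tether makes the tetra-ortho coupling intramolecular and allows only C6 on unit 1, while the iodide sits at the innately reactive C8 of a 5,7-dialkoxyflavone.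
- Where it is equal or better: convergence and avoidance of ring construction are better than in the chosen plan. The overall step count would be about equal.
- Against: the unsymmetrical formaldehyde acetal has to be built on the chelated, weakly nucleophilic 5-hydroxyl. Seven-membered closure by direct arylation is less favourable than five- or six-membered closure. After A5 the acetal must be cleaved under acid that spares three benzyl ethers and does not trigger 6/8 isomerization, and O7'' must then be methylated in the presence of O5.
- Comparison: the tether carbon is added and removed, whereas every carbon of the pyrone in the chosen plan ends in the target. The mechanistic risk is concentrated in acetal formation and removal, not in the coupling.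

Alternative 3: The O1–C2 bond of unit 1 is cut and reconnected in thought to O5, so the 6,8''-biflavone is traced to the 8,8''-linked isomer A6. In hot HCl–acetic acid the pyranone of unit 1 would open to the aryl 1,3-diketone, rotate and reclose through the former O5 to give A7, the 5''-O-methyl ether of the target. Unit 2 cannot move because O5'' is methylated.
- In favour: both coupling partners would carry their handle at C8, the position that electrophiles attack in 5,7-dialkoxyflavones.
- Where it is equal or better: fragment preparation is better, since the three-step 7-benzylation, 6-iodination and 5-benzylation sequence of the chosen plan becomes unnecessary. The route could be shorter overall.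
- Against: the step is an equilibrium between two isomers of similar congestion, with no structural bias toward full conversion, and the isomers are closely similar to separate. Hot acid may start to cleave the 5''-methyl ether and so let unit 2 migrate as well. A7 still needs peri-selective demethylation at O5'' beside two methyl ethers that must stay. The 8,8'' coupling is as hindered as the 6,8'' coupling, so the hardest bond is no easier.
- Comparison: the chosen plan sets the linkage kinetically and irreversibly; this alternative trades control for brevity.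

Key step: step 9

Assumption: the target carries no axial descriptor, so no control of the C6–C8'' axis is attempted; 18 is expected as the racemate if the axis is configurationally stable.

Remarks on structure and sequence:
- The ring-opened ester 13 keeps the ester carbon and the C4 methylene cis across C2=C3, as in the lactone. By the sequence rules this isomer is (2E), not (2Z), because the ester outranks the aryl group on C2 and the methoxyl outranks C4 on C3.
- C3 of the pyrone is iodinated and coupled before the side chain is attached. A 6-(2-oxoalkyl) chain would offer an active methylene to the iodinating agent and would cyclize prematurely in the aqueous base of the coupling.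
- The p-coumaroyl unit is taken from commercial 4-(benzyloxy)benzaldehyde, which gives the protected Weinreb amide in one step.

**Step 1**
Reactants: 1 acacetin (5,7-dihydroxy-4'-methoxyflavone)
Product: 2 7-benzyloxy-5-hydroxy-4'-methoxyflavone
Conditions: BnBr (1.1 equiv), K2CO3, acetone, reflux
Reagents that add atoms: benzyl bromide, BrCc1ccccc1
Why: Williamson etherification; the 7-OH is the most acidic phenol of 1 and the 5-OH is held in a hydrogen bond to the C4 carbonyl, so one equivalent of benzyl bromide with a weak base should alkylate O7 only.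

**Step 2**
Reactants: 2 7-benzyloxy-5-hydroxy-4'-methoxyflavone
Product: 3 7-benzyloxy-5-hydroxy-6-iodo-4'-methoxyflavone
Conditions: BnNMe3·ICl2, CaCO3, CH2Cl2–MeOH, rt
Reagents that add atoms: benzyltrimethylammonium dichloroiodate, C[N+](C)(C)Cc1ccccc1.Cl[I-]Cl
Why: Electrophilic aromatic iodination; with the chelated 5-OH free, dichloroiodate iodination of 5-hydroxy-7-alkoxyflavones goes ortho to that hydroxyl (C6) and not to C8, and CaCO3 takes up the HCl.

**Step 3**
Reactants: 3 7-benzyloxy-5-hydroxy-6-iodo-4'-methoxyflavone
Product: 4 5,7-dibenzyloxy-6-iodo-4'-methoxyflavone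
Conditions: BnBr, K2CO3, DMF, 70 °C
Reagents that add atoms: benzyl bromide, BrCc1ccccc1
Why: Williamson etherification of the chelated, flanked 5-OH needs DMF and heat but has no competing site; the ether removes the acidic proton before the palladium steps and blocks O5 against any later pyranone reclosure.

**Step 4**
Reactants: 4 5,7-dibenzyloxy-6-iodo-4'-methoxyflavone
Product: 5 5,7-dibenzyloxy-4'-methoxy-6-(4,4,5,5-tetramethyl-1,3,2-dioxaborolan-2-yl)flavone
Conditions: HBpin, Et3N, PdCl2(MeCN)2 (cat.), SPhos, 1,4-dioxane, 80 °C
Reagents that add atoms: pinacolborane, CC1(C)OBOC1(C)C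
Why: Palladium-catalysed borylation of an aryl iodide with pinacolborane (Miyaura–Masuda type): oxidative addition to zerovalent palladium, then boryl transfer from the amine-activated borane. The dialkylbiarylphosphine is chosen for the two ortho benzyloxy groups, and the chromone carbonyl is not reduced by pinacolborane under these conditions.

**Step 5**
Reactants: 6 4-methoxy-6-methyl-2H-pyran-2-one
Product: 7 3-iodo-4-methoxy-6-methyl-2H-pyran-2-one
Conditions: NIS, CF3CO2H (cat.), MeCN, rt to 50 °C
Reagents that add atoms: N-iodosuccinimide, O=C1CCC(=O)N1I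
Why: Electrophilic iodination at C3, the β-carbon of the 4-methoxy enol ether and the most nucleophilic ring position of 4-methoxy-2-pyrones; it is done on the simple pyrone so that no active methylene or enone is present.

**Step 6**
Reactants: 5 5,7-dibenzyloxy-4'-methoxy-6-(pinacolboryl)flavone; 7 3-iodo-4-methoxy-6-methyl-2H-pyran-2-one
Product: 8 3-(5,7-dibenzyloxy-4'-methoxyflavon-6-yl)-4-methoxy-6-methyl-2H-pyran-2-one
Conditions: Pd(OAc)2 (cat.), SPhos, K3PO4, toluene–H2O (10:1), 90 °C, excess of 5
Reagents that add atoms: none
Why: Suzuki–Miyaura coupling; the electron-poor 3-iodopyrone adds oxidatively with ease, and SPhos is suited to di-ortho-substituted, electron-rich boron partners and tetra-ortho-substituted products. K3PO4 in toluene–water should leave the 4-methoxy-2-pyrone lactone intact, and the excess of 5 allows for protodeboronation.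

**Step 7**
Reactants: 9 4-(benzyloxy)benzaldehyde; 10 diethyl [2-(methoxy(methyl)amino)-2-oxoethyl]phosphonate
Product: 11 (E)-3-[4-(benzyloxy)phenyl]-N-methoxy-N-methylprop-2-enamide
Conditions: NaH, THF, 0 °C to rt
Reagents that add atoms: none
Why: Horner–Wadsworth–Emmons olefination with a stabilized phosphonate anion, which gives the E alkene.

**Step 8**
Reactants: 8 3-(5,7-dibenzyloxy-4'-methoxyflavon-6-yl)-4-methoxy-6-methyl-2H-pyran-2-one; 11 (E)-3-[4-(benzyloxy)phenyl]-N-methoxy-N-methylprop-2-enamide
Product: 12 3-(5,7-dibenzyloxy-4'-methoxyflavon-6-yl)-4-methoxy-6-[(E)-4-(4-benzyloxyphenyl)-2-oxobut-3-enyl]-2H-pyran-2-one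
Conditions: LiN(SiMe3)2 (2.5 equiv), THF, −78 °C; then 11, −78 to −20 °C; aq. NH4Cl
Reagents that add atoms: none
Why: Claisen-type acylation of a vinylogous lactone enolate with a Weinreb amide; LiN(SiMe3)2 removes a proton from the 6-methyl group, whose anion is delocalized into the lactone, and is too weak to metalate the vinylic C3–H of the flavone. The chelated tetrahedral adduct prevents double addition, and the second equivalent of base is taken up by the more acidic product.

**Step 9**
Reactants: 12 3-(5,7-dibenzyloxy-4'-methoxyflavon-6-yl)-4-methoxy-6-[(E)-4-(4-benzyloxyphenyl)-2-oxobut-3-enyl]-2H-pyran-2-one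
Product: 14 (E)-1-[3-(5,7-dibenzyloxy-4'-methoxyflavon-6-yl)-2,6-dihydroxy-4-methoxyphenyl]-3-[4-(benzyloxy)phenyl]prop-2-en-1-one, via ring-opened methyl ester 13 (not isolated)
Conditions: Mg(OMe)2 (excess, freshly made), MeOH–THF, 65 °C; then cold 1 M HCl, brief work-up
Reagents that add atoms: none
Why: Methoxide adds to the lactone carbonyl of 12 and the ring opens at the acyl–oxygen bond to the magnesium enolate of ester 13, in which the ester carbon and C4 remain cis on the C2=C3 bond (2E); only this geometry can cyclize. The magnesium-bound enolate of the 5,7-dicarbonyl unit then attacks the ester through C6 in an intramolecular Claisen condensation (6-exo-trig), which forms the C4a''–C8a'' bond; loss of methoxide and enolization give the aromatic ring, so the net change is an isomerization. The closest known reaction type is the Mg(OMe)2-mediated conversion of 6-(2-oxoalkyl)-4-methoxy-2-pyrones and of 3,5,7-triketo esters into acylphloroglucinols. No stereocentre is formed and the E enone is carried through unchanged. The step needs Claisen closure to beat aldol closure: the aldol mode (C2 onto the C7 ketone) would make C2 quaternary and unable to aromatize, because C2 bears the flavonyl group, and magnesium chelation of the diketonate favours C-acylation and damps retro-Claisen cleavage of the side chain. Benzyl and methyl ethers are inert, methoxide addition to C2 of the flavone of unit 1 is reversible, and exchange at the methoxy-bearing C3 of 13 is degenerate in methanol. The work-up is kept cold and short so that 14 does not isomerize to a flavanone through either hydroxyl.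

**Step 10**
Reactants: 14 (E)-1-[3-(5,7-dibenzyloxy-4'-methoxyflavon-6-yl)-2,6-dihydroxy-4-methoxyphenyl]-3-[4-(benzyloxy)phenyl]prop-2-en-1-one
Product: 15 (E)-1-[6-(benzyloxy)-3-(5,7-dibenzyloxy-4'-methoxyflavon-6-yl)-2-hydroxy-4-methoxyphenyl]-3-[4-(benzyloxy)phenyl]prop-2-en-1-one
Conditions: BnBr (1.05 equiv), K2CO3, acetone, rt
Reagents that add atoms: benzyl bromide, BrCc1ccccc1
Why: Williamson etherification under steric control; the hydroxyl next to C–H is accessible, whereas the other lies between the cinnamoyl group and the 2,6-dibenzyloxyaryl ring and stays hydrogen-bonded to the ketone once its neighbour is alkylated, so one equivalent of benzyl bromide should stop at the monoether.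

**Step 11**
Reactants: 15 (E)-1-[6-(benzyloxy)-3-(5,7-dibenzyloxy-4'-methoxyflavon-6-yl)-2-hydroxy-4-methoxyphenyl]-3-[4-(benzyloxy)phenyl]prop-2-en-1-one
Product: 17 5,7-dibenzyloxy-6-[5-benzyloxy-2-(4-benzyloxyphenyl)-7-methoxy-4-oxo-4H-chromen-8-yl]-2-(4-methoxyphenyl)-4H-chromen-4-one, via flavanone 16 (not isolated)
Conditions: I2 (0.1 equiv), DMSO, 120 °C
Reagents that add atoms: none
Why: Iodine–DMSO oxidative cyclization of a 2'-hydroxychalcone; oxa-Michael addition of the only free hydroxyl gives flavanone 16, α-iodination and loss of HI give the flavone, and DMSO reoxidizes HI to I2. Because the exposed oxygen is a benzyl ether, ring C can only close through the oxygen next to the biaryl bond, which fixes the 8''-linkage; the transient C2'' stereocentre of 16 is destroyed.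

**Step 12**
Reactants: 17 5,7-dibenzyloxy-6-[5-benzyloxy-2-(4-benzyloxyphenyl)-7-methoxy-4-oxo-4H-chromen-8-yl]-2-(4-methoxyphenyl)-4H-chromen-4-one
Product: 18 5,7-dihydroxy-6-[5-hydroxy-2-(4-hydroxyphenyl)-7-methoxy-4-oxo-4H-chromen-8-yl]-2-(4-methoxyphenyl)-4H-chromen-4-one (target)
Conditions: H2 (1 atm), 10% Pd/C, THF–MeOH, rt
Reagents that add atoms: none
Why: Catalytic hydrogenolysis of four benzyl aryl ethers; the C2=C3 bonds of flavones are aryl-conjugated vinylogous esters and should not be reduced at room temperature and 1 atm, and the two methyl ethers are untouched.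

**Compound list**

1 | acacetin (5,7-dihydroxy-4'-methoxyflavone) | COc1ccc(cc1)-c1cc(=O)c2c(O)cc(O)cc2o1 | starting material
2 | 7-benzyloxy-5-hydroxy-4'-methoxyflavone | COc1ccc(cc1)-c1cc(=O)c2c(O)cc(OCc3ccccc3)cc2o1 | intermediate
3 | 7-benzyloxy-5-hydroxy-6-iodo-4'-methoxyflavone | COc1ccc(cc1)-c1cc(=O)c2c(O)c(I)c(OCc3ccccc3)cc2o1 | intermediate
4 | 5,7-dibenzyloxy-6-iodo-4'-methoxyflavone | COc1ccc(cc1)-c1cc(=O)c2c(OCc3ccccc3)c(I)c(OCc3ccccc3)cc2o1 | intermediate
5 | 5,7-dibenzyloxy-4'-methoxy-6-(4,4,5,5-tetramethyl-1,3,2-dioxaborolan-2-yl)flavone | COc1ccc(cc1)-c1cc(=O)c2c(OCc3ccccc3)c(B3OC(C)(C)C(C)(C)O3)c(OCc3ccccc3)cc2o1 | intermediate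
6 | 4-methoxy-6-methyl-2H-pyran-2-one | COc1cc(C)oc(=O)c1 | starting material
7 | 3-iodo-4-methoxy-6-methyl-2H-pyran-2-one | COc1cc(C)oc(=O)c1I | intermediate
8 | 3-(5,7-dibenzyloxy-4'-methoxyflavon-6-yl)-4-methoxy-6-methyl-2H-pyran-2-one | COc1cc(C)oc(=O)c1-c1c(OCc2ccccc2)cc2oc(-c3ccc(OC)cc3)cc(=O)c2c1OCc1ccccc1 | intermediate
9 | 4-(benzyloxy)benzaldehyde | O=Cc1ccc(OCc2ccccc2)cc1 | starting material
10 | diethyl [2-(methoxy(methyl)amino)-2-oxoethyl]phosphonate | CCOP(=O)(CC(=O)N(C)OC)OCC | starting material
11 | (E)-3-[4-(benzyloxy)phenyl]-N-methoxy-N-methylprop-2-enamide | CON(C)C(=O)/C=C/c1ccc(OCc2ccccc2)cc1 | intermediate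
12 | 3-(5,7-dibenzyloxy-4'-methoxyflavon-6-yl)-4-methoxy-6-[(E)-4-(4-benzyloxyphenyl)-2-oxobut-3-enyl]-2H-pyran-2-one | O=c1oc(CC(=O)/C=C/c2ccc(OCc3ccccc3)cc2)cc(OC)c1-c1c(OCc2ccccc2)cc2oc(-c3ccc(OC)cc3)cc(=O)c2c1OCc1ccccc1 | intermediate (precursor of the key step)
13 | methyl (2E,8E)-9-[4-(benzyloxy)phenyl]-2-(5,7-dibenzyloxy-4'-methoxyflavon-6-yl)-3-methoxy-5,7-dioxonona-2,8-dienoate | COC(=O)/C(=C(OC)\CC(=O)CC(=O)/C=C/c1ccc(OCc2ccccc2)cc1)c1c(OCc2ccccc2)cc2oc(-c3ccc(OC)cc3)cc(=O)c2c1OCc1ccccc1 | intermediate (not isolated)
14 | (E)-1-[3-(5,7-dibenzyloxy-4'-methoxyflavon-6-yl)-2,6-dihydroxy-4-methoxyphenyl]-3-[4-(benzyloxy)phenyl]prop-2-en-1-one | O=C(/C=C/c1ccc(OCc2ccccc2)cc1)c1c(O)cc(OC)c(-c2c(OCc3ccccc3)cc3oc(-c4ccc(OC)cc4)cc(=O)c3c2OCc2ccccc2)c1O | intermediate (product of the key step)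
15 | (E)-1-[6-(benzyloxy)-3-(5,7-dibenzyloxy-4'-methoxyflavon-6-yl)-2-hydroxy-4-methoxyphenyl]-3-[4-(benzyloxy)phenyl]prop-2-en-1-one | O=C(/C=C/c1ccc(OCc2ccccc2)cc1)c1c(OCc2ccccc2)cc(OC)c(-c2c(OCc3ccccc3)cc3oc(-c4ccc(OC)cc4)cc(=O)c3c2OCc2ccccc2)c1O | intermediate
16 | 5-benzyloxy-2-(4-benzyloxyphenyl)-8-(5,7-dibenzyloxy-4'-methoxyflavon-6-yl)-7-methoxychroman-4-one (C2 unassigned, mixture) | O=C1CC(c2ccc(OCc3ccccc3)cc2)Oc2c1c(OCc1ccccc1)cc(OC)c2-c1c(OCc2ccccc2)cc2oc(-c3ccc(OC)cc3)cc(=O)c2c1OCc1ccccc1 | intermediate (not isolated)
17 | 5,7-dibenzyloxy-6-[5-benzyloxy-2-(4-benzyloxyphenyl)-7-methoxy-4-oxo-4H-chromen-8-yl]-2-(4-methoxyphenyl)-4H-chromen-4-one | COc1ccc(-c2cc(=O)c3c(OCc4ccccc4)c(-c4c(OC)cc(OCc5ccccc5)c5c(=O)cc(-c6ccc(OCc7ccccc7)cc6)oc45)c(OCc4ccccc4)cc3o2)cc1 | intermediate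
18 | 5,7-dihydroxy-6-[5-hydroxy-2-(4-hydroxyphenyl)-7-methoxy-4-oxo-4H-chromen-8-yl]-2-(4-methoxyphenyl)-4H-chromen-4-one (CNP0290866.0) | COc1ccc(-c2cc(=O)c3c(O)c(-c4c(OC)cc(O)c5c(=O)cc(-c6ccc(O)cc6)oc45)c(O)cc3o2)cc1 | target

**Step count and least certain steps**

Total: 12 steps. Longest linear sequence: 10 steps (1, 2, 3, 4, 6, 8, 9, 10, 11, 12, from acacetin).

Step 9 (key step). The Claisen closure has to reach an ester whose α-carbon carries a 2,6-dibenzyloxyaryl group, so it may be slow. That leaves time for methoxide-induced retro-Claisen cleavage of the dicarbonyl side chain, conjugate addition of methoxide to the enone, and oxa-Michael closure of the product through the exposed hydroxyl. Fallback, setting out from 5 and returning at 15: ring A of unit 2 is brought in preformed.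
- Commercial 1-(2,6-dihydroxy-4-methoxyphenyl)ethanone, whose two hydroxyls are equivalent, is monobenzylated (BnBr, K2CO3, acetone) to 1-[2-(benzyloxy)-6-hydroxy-4-methoxyphenyl]ethanone F1.
- F1 is iodinated ortho to the remaining chelated hydroxyl (BnNMe3·ICl2, CaCO3, CH2Cl2–MeOH) to 1-[6-(benzyloxy)-2-hydroxy-3-iodo-4-methoxyphenyl]ethanone F2.
- F2 is coupled with 5 under the conditions of step 6 to 1-[6-(benzyloxy)-3-(5,7-dibenzyloxy-4'-methoxyflavon-6-yl)-2-hydroxy-4-methoxyphenyl]ethanone F3.
- Claisen–Schmidt condensation of F3 with 9 (KOH, EtOH–THF, rt) gives 15.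

Step 6. Protodeboronation of the di-ortho-alkoxy boron partner may outrun transmetalation, and reductive elimination to a tetra-ortho-substituted bond is slow. Fallback, setting out from 4 and returning at 8 (it also bypasses step 4): the bond is made by ligand coupling on lead instead of palladium cross-coupling.
- 4 is stannylated ((Bu3Sn)2, Pd(PPh3)4, toluene, 110 °C) to 5,7-dibenzyloxy-4'-methoxy-6-(tributylstannyl)flavone F4.
- Tin–lead exchange (Pb(OAc)4, catalytic Hg(OAc)2, CHCl3) gives (5,7-dibenzyloxy-4'-methoxyflavon-6-yl)lead triacetate F5.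
- Pinhey-type arylation of commercial 4-hydroxy-6-methyl-2H-pyran-2-one at C3 (pyridine, CHCl3, 40–60 °C) gives 3-(5,7-dibenzyloxy-4'-methoxyflavon-6-yl)-4-hydroxy-6-methyl-2H-pyran-2-one F6.
- O-methylation of F6 (Me2SO4, K2CO3, acetone) gives 8.

Step 8. The delocalized pyrone anion may add slowly or in conjugate fashion to the unsaturated Weinreb amide, and the excess base may attack the flavone of unit 1 on warming. Fallback, setting out from 8 and 11 and returning at 12: the carbon–carbon bond is made by aldol addition with one equivalent of base, and the ketone is generated by oxidation.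
- 11 is reduced (i-Bu2AlH, THF, −78 °C) to (E)-3-[4-(benzyloxy)phenyl]prop-2-enal F7.
- The lithium dienolate of 8 (LiN(SiMe3)2, 1.1 equiv, THF, −78 °C) adds 1,2 to F7, with a cold quench, to give 3-(5,7-dibenzyloxy-4'-methoxyflavon-6-yl)-6-[(E)-4-(4-benzyloxyphenyl)-2-hydroxybut-3-enyl]-4-methoxy-2H-pyran-2-one F8.
- Oxidation of the allylic alcohol F8 (MnO2, CH2Cl2, or Dess–Martin periodinane) gives 12.

Step 10. Under carbonate the chalcone phenoxide may close to a flavanone through either hydroxyl before it is alkylated, and some alkylation may occur at the hindered oxygen; both would erode the regiocontrol of ring C. Fallback, setting out from 14 and returning at 15: Mitsunobu etherification (BnOH, PPh3, DIAD, THF, 0 °C). This runs without a free phenoxide, is more sensitive to steric hindrance than phenoxide alkylation, and leaves the hindered, chelated hydroxyl alone. No new compound is made.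

**Further compounds**

F1 | step 9 | 1-[2-(benzyloxy)-6-hydroxy-4-methoxyphenyl]ethanone | CC(=O)c1c(O)cc(OC)cc1OCc1ccccc1
F2 | step 9 | 1-[6-(benzyloxy)-2-hydroxy-3-iodo-4-methoxyphenyl]ethanone | CC(=O)c1c(O)c(I)c(OC)cc1OCc1ccccc1
F3 | step 9 | 1-[6-(benzyloxy)-3-(5,7-dibenzyloxy-4'-methoxyflavon-6-yl)-2-hydroxy-4-methoxyphenyl]ethanone | CC(=O)c1c(OCc2ccccc2)cc(OC)c(c1O)-c1c(OCc2ccccc2)cc2oc(-c3ccc(OC)cc3)cc(=O)c2c1OCc1ccccc1
F4 | step 6 | 5,7-dibenzyloxy-4'-methoxy-6-(tributylstannyl)flavone | COc1ccc(cc1)-c1cc(=O)c2c(OCc3ccccc3)c([Sn](CCCC)(CCCC)CCCC)c(OCc3ccccc3)cc2o1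
F5 | step 6 | (5,7-dibenzyloxy-4'-methoxyflavon-6-yl)lead triacetate | COc1ccc(cc1)-c1cc(=O)c2c(OCc3ccccc3)c([Pb](OC(C)=O)(OC(C)=O)OC(C)=O)c(OCc3ccccc3)cc2o1
F6 | step 6 | 3-(5,7-dibenzyloxy-4'-methoxyflavon-6-yl)-4-hydroxy-6-methyl-2H-pyran-2-one | Cc1cc(O)c(c(=O)o1)-c1c(OCc2ccccc2)cc2oc(-c3ccc(OC)cc3)cc(=O)c2c1OCc1ccccc1
F7 | step 8 | (E)-3-[4-(benzyloxy)phenyl]prop-2-enal | O=C/C=C/c1ccc(OCc2ccccc2)cc1
F8 | step 8 | 3-(5,7-dibenzyloxy-4'-methoxyflavon-6-yl)-6-[(E)-4-(4-benzyloxyphenyl)-2-hydroxybut-3-enyl]-4-methoxy-2H-pyran-2-one (racemic alcohol) | O=c1oc(CC(O)/C=C/c2ccc(OCc3ccccc3)cc2)cc(OC)c1-c1c(OCc2ccccc2)cc2oc(-c3ccc(OC)cc3)cc(=O)c2c1OCc1ccccc1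
F0 | step 10 | none | none
A1 | alternative 1 | 4-[2-(4-benzyloxyphenyl)-5,7-dimethoxy-4-oxo-4H-chromen-8-yl]-2-[(tert-butyldimethylsilyloxy)methyl]-3-ethoxycyclobut-2-en-1-one (racemic) | O=C1C(CO[Si](C)(C)C(C)(C)C)=C(OCC)C1c1c(OC)cc(OC)c2c(=O)cc(-c3ccc(OCc4ccccc4)cc3)oc12
A2 | alternative 1 | (triisopropylsilyloxy)acetylene | C#CO[Si](C(C)C)(C(C)C)C(C)C
A3 | alternative 1 | 2-(flavon-8-yl)-3-ethoxy-4-[(tert-butyldimethylsilyloxy)methyl]-5-(triisopropylsilyloxy)phenol | Oc1cc(O[Si](C(C)C)(C(C)C)C(C)C)c(CO[Si](C)(C)C(C)(C)C)c(OCC)c1-c1c(OC)cc(OC)c2c(=O)cc(-c3ccc(OCc4ccccc4)cc3)oc12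
A4 | alternative 2 | 7-benzyloxy-5-{[5-benzyloxy-2-(4-benzyloxyphenyl)-8-iodo-4-oxo-4H-chromen-7-yl]oxymethoxy}-2-(4-methoxyphenyl)-4H-chromen-4-one | COc1ccc(cc1)-c1cc(=O)c2c(OCOc3cc(OCc4ccccc4)c4c(=O)cc(-c5ccc(OCc6ccccc6)cc5)oc4c3I)cc(OCc3ccccc3)cc2o1
A5 | alternative 2 | O5,O7''-methylene-bridged 6,8''-biflavone tribenzyl ether | COc1ccc(cc1)-c1cc(=O)c2c3OCOc4cc(OCc5ccccc5)c5c(=O)cc(-c6ccc(OCc7ccccc7)cc6)oc5c4-c3c(OCc3ccccc3)cc2o1
A6 | alternative 3 | 5,7-dihydroxy-8-[2-(4-hydroxyphenyl)-5,7-dimethoxy-4-oxo-4H-chromen-8-yl]-2-(4-methoxyphenyl)-4H-chromen-4-one (8,8''-linked) | COc1ccc(cc1)-c1cc(=O)c2c(O)cc(O)c(-c3c(OC)cc(OC)c4c(=O)cc(-c5ccc(O)cc5)oc34)c2o1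
A7 | alternative 3 | 5''-O-methyl ether of the target (6,8''-linked) | COc1ccc(cc1)-c1cc(=O)c2c(O)c(-c3c(OC)cc(OC)c4c(=O)cc(-c5ccc(O)cc5)oc34)c(O)cc2o1
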